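**Plan**
- Retrosynthesis: the four O–CH3 bonds and two temporary C–Br bonds are removed last. The dihydrofuran is then cut at C3–C3a and O1–C2 into a 4‑hydroxystilbene (rings B and C) and a 4,6‑dibromo‑5‑(arylethyl)resorcinol (rings A and D). Each partner is cut at its central two‑carbon link by an olefination.
- Enabling feature: the ring O1–C2–C3–C3a–C7a is fused to ring A at C3a, the carbon lying between O1 and the C4 hydroxyl, and C2 is benzylic to ring B, whose oxygen para to C2 can carry a phenoxyl radical and then a quinone methide. Ring A is symmetric about its C3a–C6 axis, so C5 and C7 can be blocked by bromine and either oxygen closes to the same ring.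
- Forward: the ring A–ring D unit comes from Wittig olefination, hydrogenation and dibromination, and the ring B–ring C stilbene from a Horner–Wadsworth–Emmons reaction. One oxidative (3+2) coupling then forms C3–C3a and O1–C2, closing the only new ring, followed by resolution, debromination and demethylation.
- Stereochemistry: the trans C2/C3 relationship comes from the ring closure, and the absolute (2S,3S) configuration from resolution of the racemate on a chiral phase.

Key step: step 6

Remarks: ring A is the benzene ring of the benzofuran, ring B the aryl on C2, ring C the aryl on C3 and ring D the aryl of the side chain. The coupling is not enantioselective, so a racemate is written in the lists as both enantiomers joined by a dot.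

**Step 1**
Reactants: 1 3,5-bis(benzyloxy)benzaldehyde; 2 (4-methoxybenzyl)triphenylphosphonium chloride
Product: 3 1,3-bis(benzyloxy)-5-[2-(4-methoxyphenyl)ethenyl]benzene (E/Z mixture)
Conditions: KOtBu, THF, 0 °C → rt
Reagents that add atoms: none
Why: Wittig olefination of a semi-stabilised benzylic ylide with a non-enolisable aryl aldehyde should be reliable, and the olefin geometry does not matter because the double bond is saturated in step 2.

**Step 2**
Reactants: 3 1,3-bis(benzyloxy)-5-[2-(4-methoxyphenyl)ethenyl]benzene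
Product: 4 5-[2-(4-methoxyphenyl)ethyl]benzene-1,3-diol
Conditions: H2 (1 atm), 10% Pd/C, EtOAc/MeOH, rt
Reagents that add atoms: none
Why: heterogeneous catalytic hydrogenation should saturate the stilbene and hydrogenolyse both benzyl ethers in one operation, while the aryl methyl ether of ring D is inert.

**Step 3**
Reactants: 4 5-[2-(4-methoxyphenyl)ethyl]benzene-1,3-diol
Product: 5 4,6-dibromo-5-[2-(4-methoxyphenyl)ethyl]benzene-1,3-diol
Conditions: Br2 (2.0 equiv), CH2Cl2, −15 °C
Reagents that add atoms: bromine, BrBr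
Why: electrophilic aromatic bromination of a 5-alkylresorcinol should go first to C4 and C6 (each ortho to one hydroxyl and para to the other), leaving C2 between the hydroxyls open, and the far less activated anisole ring should not compete at low temperature with exact stoichiometry.

**Step 4**
Reactants: 6 4-hydroxy-2-methoxybenzaldehyde
Product: 7 2-methoxy-4-(methoxymethoxy)benzaldehyde
Conditions: MOMCl, K2CO3, acetone, 0 °C → rt
Reagents that add atoms: chloromethyl methyl ether, COCCl
Why: Williamson-type O-alkylation masks the para hydroxyl as an acetal, so that no phenoxide can deactivate the aldehyde towards the phosphonate carbanion in step 5.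

**Step 5**
Reactants: 7 2-methoxy-4-(methoxymethoxy)benzaldehyde; 8 diethyl (3,5-dimethoxybenzyl)phosphonate
Product: 10 (E)-4-[2-(3,5-dimethoxyphenyl)ethenyl]-3-methoxyphenol, via MOM-protected stilbene 9 (not isolated)
Conditions: KOtBu, THF, 0 °C → rt; then 2 M HCl, MeOH, 50 °C
Reagents that add atoms: none
Why: the Horner–Wadsworth–Emmons reaction of a benzylic phosphonate with an aryl aldehyde should give the E-stilbene, and acid-catalysed acetal exchange with methanol then frees the 4-hydroxyl that the oxidation needs.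

**Step 6**
Reactants: 5 4,6-dibromo-5-[2-(4-methoxyphenyl)ethyl]benzene-1,3-diol; 10 (E)-4-[2-(3,5-dimethoxyphenyl)ethenyl]-3-methoxyphenol
Product: 12 racemic trans-5,7-dibromo-3-(3,5-dimethoxyphenyl)-2-(4-hydroxy-2-methoxyphenyl)-6-[2-(4-methoxyphenyl)ethyl]-2,3-dihydro-1-benzofuran-4-ol, via para-quinone methide 11 (not isolated)
Conditions: Ag2O (1.2 equiv), 5 (3 equiv), acetone/toluene 1:2, rt, dark; 10 added over 8 h by syringe pump
Reagents that add atoms: none
Why: Ag2O (monovalent silver) should take one electron from the conjugated 4-hydroxyl of 10, the most easily oxidised phenol present, and the phenoxyl radical carries spin at the olefin carbon attached to ring C, which bonds to resorcinol carbon C2 of 5 (later C3a); loss of a second electron and a proton to silver and tautomerisation restore ring A and leave ring B as para-quinone methide 11. The closest known reaction type is the Ag2O- or FeCl3-mediated oxidative coupling of 4-hydroxystilbenes and propenylphenols with phenols to 2,3-disubstituted 2,3-dihydrobenzofurans, as in biomimetic stilbene dimerisation. The dihydrofuran ring closes by 5-exo-trig conjugate addition of a ring A hydroxyl to the exocyclic methide carbon of 11, which becomes C2. C3 is created in the C–C bond formation without facial bias, so both enantiomers arise, while C2 is set relative to C3 in the ring closure, where the two aryl groups take the less crowded trans arrangement and reversible opening through the quinone methide lets any cis isomer drain to trans. Cross-coupling over stilbene self-coupling is favoured by the threefold excess of 5 and the slow addition of 10, which keep the radical concentration low. Site selectivity on ring A is secured by the bromine atoms on C4 and C6 of 5, which leave C2 as the only open carbon, and by the twofold symmetry of 5, which makes both hydroxyls give the same product.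

**Step 7**
Reactants: 12 racemic trans-5,7-dibromo-3-(3,5-dimethoxyphenyl)-2-(4-hydroxy-2-methoxyphenyl)-6-[2-(4-methoxyphenyl)ethyl]-2,3-dihydro-1-benzofuran-4-ol
Product: 13 (2S,3S)-5,7-dibromo-3-(3,5-dimethoxyphenyl)-2-(4-hydroxy-2-methoxyphenyl)-6-[2-(4-methoxyphenyl)ethyl]-2,3-dihydro-1-benzofuran-4-ol
Conditions: preparative HPLC, amylose tris(3,5-dimethylphenylcarbamate) on silica, n-hexane/2-propanol, rt
Reagents that add atoms: none
Why: enantiomers of this compound class should separate on a polysaccharide carbamate phase without any bond change, and the two bromine atoms should allow the absolute configuration of the collected enantiomer to be assigned by anomalous-dispersion X-ray crystallography before it is carried on.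

**Step 8**
Reactants: 13 (2S,3S)-5,7-dibromo-3-(3,5-dimethoxyphenyl)-2-(4-hydroxy-2-methoxyphenyl)-6-[2-(4-methoxyphenyl)ethyl]-2,3-dihydro-1-benzofuran-4-ol
Product: 14 (2S,3S)-3-(3,5-dimethoxyphenyl)-2-(4-hydroxy-2-methoxyphenyl)-6-[2-(4-methoxyphenyl)ethyl]-2,3-dihydro-1-benzofuran-4-ol
Conditions: H2 (1 atm), 10% Pd/C, Et3N, EtOAc, rt
Reagents that add atoms: none
Why: palladium-catalysed hydrodehalogenation should cleave both aryl C–Br bonds, while the amine takes up HBr and moderates the catalyst so that the cyclic benzylic aryl ether C2–O1 is not hydrogenolysed; neither stereocentre is involved.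

**Step 9**
Reactants: 14 (2S,3S)-3-(3,5-dimethoxyphenyl)-2-(4-hydroxy-2-methoxyphenyl)-6-[2-(4-methoxyphenyl)ethyl]-2,3-dihydro-1-benzofuran-4-ol
Product: 15 (2S,3S)-2-(2,4-dihydroxyphenyl)-3-(3,5-dihydroxyphenyl)-6-[2-(4-hydroxyphenyl)ethyl]-2,3-dihydro-1-benzofuran-4-ol (CNP0329616.1)
Conditions: BBr3 (10 equiv), CH2Cl2, −78 °C → rt; then MeOH, H2O
Reagents that add atoms: none
Why: Lewis acid cleavage of the four aryl methyl ethers with BBr3 is standard for methylated oligostilbenes; the boron-bound phenols of ring B damp ionisation at C2, any opening of C2–O1 can only reclose through one of the two equivalent ring A oxygens to the same trans compound, and C3 is not touched.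

**Compound list**
1 | 3,5-bis(benzyloxy)benzaldehyde | O=Cc1cc(OCc2ccccc2)cc(OCc2ccccc2)c1 | starting material
2 | (4-methoxybenzyl)triphenylphosphonium chloride | COc1ccc(C[P+](c2ccccc2)(c2ccccc2)c2ccccc2)cc1.[Cl-] | starting material
3 | 1,3-bis(benzyloxy)-5-[2-(4-methoxyphenyl)ethenyl]benzene (E/Z mixture) | COc1ccc(C=Cc2cc(OCc3ccccc3)cc(OCc3ccccc3)c2)cc1 | intermediate
4 | 5-[2-(4-methoxyphenyl)ethyl]benzene-1,3-diol | COc1ccc(CCc2cc(O)cc(O)c2)cc1 | intermediate
5 | 4,6-dibromo-5-[2-(4-methoxyphenyl)ethyl]benzene-1,3-diol | COc1ccc(CCc2c(Br)c(O)cc(O)c2Br)cc1 | intermediate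
6 | 4-hydroxy-2-methoxybenzaldehyde | COc1cc(O)ccc1C=O | starting material
7 | 2-methoxy-4-(methoxymethoxy)benzaldehyde | COCOc1ccc(C=O)c(OC)c1 | intermediate
8 | diethyl (3,5-dimethoxybenzyl)phosphonate | CCOP(=O)(Cc1cc(OC)cc(OC)c1)OCC | starting material
9 | (E)-1-[2-(3,5-dimethoxyphenyl)ethenyl]-2-methoxy-4-(methoxymethoxy)benzene | COCOc1ccc(/C=C/c2cc(OC)cc(OC)c2)c(OC)c1 | intermediate
10 | (E)-4-[2-(3,5-dimethoxyphenyl)ethenyl]-3-methoxyphenol | COc1cc(OC)cc(/C=C/c2ccc(O)cc2OC)c1 | intermediate
11 | 4-[2-[3,5-dibromo-2,6-dihydroxy-4-[2-(4-methoxyphenyl)ethyl]phenyl]-2-(3,5-dimethoxyphenyl)ethylidene]-3-methoxycyclohexa-2,5-dien-1-one (racemic, olefin geometry not fixed) | O=C1C=CC(=C[C@H](c2c(O)c(Br)c(CCc3ccc(OC)cc3)c(Br)c2O)c2cc(OC)cc(OC)c2)C(OC)=C1.O=C1C=CC(=C[C@@H](c2c(O)c(Br)c(CCc3ccc(OC)cc3)c(Br)c2O)c2cc(OC)cc(OC)c2)C(OC)=C1 | intermediate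
12 | racemic trans-5,7-dibromo-3-(3,5-dimethoxyphenyl)-2-(4-hydroxy-2-methoxyphenyl)-6-[2-(4-methoxyphenyl)ethyl]-2,3-dihydro-1-benzofuran-4-ol ((2S,3S) and (2R,3R)) | COc1ccc(CCc2c(Br)c(O)c3c(c2Br)O[C@H](c2ccc(O)cc2OC)[C@H]3c2cc(OC)cc(OC)c2)cc1.COc1ccc(CCc2c(Br)c(O)c3c(c2Br)O[C@@H](c2ccc(O)cc2OC)[C@@H]3c2cc(OC)cc(OC)c2)cc1 | intermediate
13 | (2S,3S)-5,7-dibromo-3-(3,5-dimethoxyphenyl)-2-(4-hydroxy-2-methoxyphenyl)-6-[2-(4-methoxyphenyl)ethyl]-2,3-dihydro-1-benzofuran-4-ol | COc1ccc(CCc2c(Br)c(O)c3c(c2Br)O[C@H](c2ccc(O)cc2OC)[C@H]3c2cc(OC)cc(OC)c2)cc1 | intermediate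
14 | (2S,3S)-3-(3,5-dimethoxyphenyl)-2-(4-hydroxy-2-methoxyphenyl)-6-[2-(4-methoxyphenyl)ethyl]-2,3-dihydro-1-benzofuran-4-ol | COc1ccc(CCc2cc(O)c3c(c2)O[C@H](c2ccc(O)cc2OC)[C@H]3c2cc(OC)cc(OC)c2)cc1 | intermediate
15 | (2S,3S)-2-(2,4-dihydroxyphenyl)-3-(3,5-dihydroxyphenyl)-6-[2-(4-hydroxyphenyl)ethyl]-2,3-dihydro-1-benzofuran-4-ol | Oc1ccc(CCc2cc(O)c3c(c2)O[C@H](c2ccc(O)cc2O)[C@H]3c2cc(O)cc(O)c2)cc1 | target

Total step count: 9 (eight reactions and one chromatographic resolution).
Longest linear sequence: 7 steps (steps 1, 2, 3, 6, 7, 8, 9).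

**Steps most likely to fail**

Step 6. Self-coupling of the stilbene-derived radical (through ring B C5 or the olefin carbon) may outrun its capture by the bromine-deactivated resorcinol, or radical attack at the bromine-bearing carbons may consume 5. The fallback sets out from 5, comes back at 15, and builds the same ring stepwise without an oxidant.
- 5 is mono-O-alkylated with commercial 2-bromo-1-(3,5-dimethoxyphenyl)ethanone (K2CO3, acetone) to the aryloxy ketone 2-[2,4-dibromo-5-hydroxy-3-[2-(4-methoxyphenyl)ethyl]phenoxy]-1-(3,5-dimethoxyphenyl)ethanone F1.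
- Acid cyclodehydration (Bi(OTf)3, 1,2-dichloroethane, reflux) can close only at the carbon between the two oxygens and should give 5,7-dibromo-3-(3,5-dimethoxyphenyl)-6-[2-(4-methoxyphenyl)ethyl]-1-benzofuran-4-ol F2.
- The bromines are then removed (H2, Pd/C, Et3N, EtOAc) to give 3-(3,5-dimethoxyphenyl)-6-[2-(4-methoxyphenyl)ethyl]-1-benzofuran-4-ol F3.
- C2–H arylation with 1-bromo-2,4-dimethoxybenzene (Pd(OAc)2, PCy3·HBF4, pivalic acid, K2CO3, DMA, 110 °C) should give 2-(2,4-dimethoxyphenyl)-3-(3,5-dimethoxyphenyl)-6-[2-(4-methoxyphenyl)ethyl]-1-benzofuran-4-ol F4.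
- Ionic hydrogenation (Et3SiH, CF3CO2H, CH2Cl2, 0 °C) is expected to give racemic trans-2-(2,4-dimethoxyphenyl)-3-(3,5-dimethoxyphenyl)-6-[2-(4-methoxyphenyl)ethyl]-2,3-dihydro-1-benzofuran-4-ol F5.
- Chiral HPLC as in step 7 gives the (2S,3S) enantiomer of that dihydrobenzofuran F6, and BBr3 as in step 9, now cleaving five methyl ethers, leads to 15.

Step 9. Cleavage at the hindered ortho-methoxy group of ring B may stay incomplete, and acid-promoted opening at C2–O1 or air oxidation may erode the free hexaphenol while it is separated from boron residues. The fallback sets out from 14, comes back at 15, and changes the endgame to capture and release.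
- After the BBr3 treatment and methanol quench the crude material is not purified but peracetylated (Ac2O, pyridine, DMAP) to the hexaacetate of (2S,3S)-2-(2,4-dihydroxyphenyl)-3-(3,5-dihydroxyphenyl)-6-[2-(4-hydroxyphenyl)ethyl]-2,3-dihydro-1-benzofuran-4-ol F7.
- This neutral, air-stable compound can be chromatographed or crystallised free of partly cleaved material, which is recycled.
- Mild methanolysis (catalytic K2CO3, MeOH, 0 °C, argon, then dilute acid) should release 15 without any Lewis acid.

Step 7. The enantiomers may separate poorly, or the loading on the chiral phase may be too small for useful throughput. The fallback sets out from 12, comes back at 13, and replaces the chiral phase by covalent diastereomers.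
- Both phenols of 12 are acylated with (1S)-camphanic chloride (Et3N, DMAP, CH2Cl2).
- This gives the bis[(1S,4R)-camphanate] of the (2S,3S) enantiomer F8 and the bis[(1S,4R)-camphanate] of the (2R,3R) enantiomer F9, which should be separable on silica or by crystallisation.
- Methanolysis of the first (K2CO3, MeOH, 0 °C) returns 13.

**Further compounds**
F1 | step 6 | 2-[2,4-dibromo-5-hydroxy-3-[2-(4-methoxyphenyl)ethyl]phenoxy]-1-(3,5-dimethoxyphenyl)ethanone | COc1ccc(CCc2c(Br)c(O)cc(OCC(=O)c3cc(OC)cc(OC)c3)c2Br)cc1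
F2 | step 6 | 5,7-dibromo-3-(3,5-dimethoxyphenyl)-6-[2-(4-methoxyphenyl)ethyl]-1-benzofuran-4-ol | COc1ccc(CCc2c(Br)c(O)c3c(c2Br)occ3-c2cc(OC)cc(OC)c2)cc1
F3 | step 6 | 3-(3,5-dimethoxyphenyl)-6-[2-(4-methoxyphenyl)ethyl]-1-benzofuran-4-ol | COc1ccc(CCc2cc(O)c3c(c2)occ3-c2cc(OC)cc(OC)c2)cc1
F4 | step 6 | 2-(2,4-dimethoxyphenyl)-3-(3,5-dimethoxyphenyl)-6-[2-(4-methoxyphenyl)ethyl]-1-benzofuran-4-ol | COc1ccc(CCc2cc(O)c3c(c2)oc(-c2ccc(OC)cc2OC)c3-c2cc(OC)cc(OC)c2)cc1
F5 | step 6 | racemic trans-2-(2,4-dimethoxyphenyl)-3-(3,5-dimethoxyphenyl)-6-[2-(4-methoxyphenyl)ethyl]-2,3-dihydro-1-benzofuran-4-ol | COc1ccc(CCc2cc(O)c3c(c2)O[C@H](c2ccc(OC)cc2OC)[C@H]3c2cc(OC)cc(OC)c2)cc1.COc1ccc(CCc2cc(O)c3c(c2)O[C@@H](c2ccc(OC)cc2OC)[C@@H]3c2cc(OC)cc(OC)c2)cc1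
F6 | step 6 | (2S,3S)-2-(2,4-dimethoxyphenyl)-3-(3,5-dimethoxyphenyl)-6-[2-(4-methoxyphenyl)ethyl]-2,3-dihydro-1-benzofuran-4-ol | COc1ccc(CCc2cc(O)c3c(c2)O[C@H](c2ccc(OC)cc2OC)[C@H]3c2cc(OC)cc(OC)c2)cc1
F7 | step 9 | hexaacetate of (2S,3S)-2-(2,4-dihydroxyphenyl)-3-(3,5-dihydroxyphenyl)-6-[2-(4-hydroxyphenyl)ethyl]-2,3-dihydro-1-benzofuran-4-ol | CC(=O)Oc1ccc(CCc2cc(OC(C)=O)c3c(c2)O[C@H](c2ccc(OC(C)=O)cc2OC(C)=O)[C@H]3c2cc(OC(C)=O)cc(OC(C)=O)c2)cc1
F8 | step 7 | bis[(1S,4R)-camphanate] of the (2S,3S) enantiomer of 12 | COc1ccc(CCc2c(Br)c(OC(=O)[C@@]45CC[C@@](C)(C(=O)O4)C5(C)C)c3c(c2Br)O[C@H](c2ccc(OC(=O)[C@@]45CC[C@@](C)(C(=O)O4)C5(C)C)cc2OC)[C@H]3c2cc(OC)cc(OC)c2)cc1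
F9 | step 7 | bis[(1S,4R)-camphanate] of the (2R,3R) enantiomer of 12 | COc1ccc(CCc2c(Br)c(OC(=O)[C@@]45CC[C@@](C)(C(=O)O4)C5(C)C)c3c(c2Br)O[C@@H](c2ccc(OC(=O)[C@@]45CC[C@@](C)(C(=O)O4)C5(C)C)cc2OC)[C@@H]3c2cc(OC)cc(OC)c2)cc1
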